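**Retrosynthetic overview**
1. The target comes from its C3 ketone by a hydride reduction that sets the last stereocentre.
2. The C3 ketone comes from a spiro[5.5]undecatrienone in one acid cascade that copies the presumed biosynthesis (chamigrenyl cation → myltaylyl cation → cyclomyltaylane): C1–C9 closes the bicyclo[2.2.1] ring, C8–C10 closes the cyclopropane, and acetate capture puts the oxygen on C11.
3. The trienone comes from a spiro Diels–Alder adduct by C1 homologation with carbonyl transposition, α′-hydroxylation and 1,4-elimination to the ring-B diene.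
4. The adduct comes from an enantioselective Diels–Alder reaction of a dimedone-derived α-methylene vinylogous ester with a dienyl pivalate made from tiglic aldehyde.
5. Ring order: A (from dimedone) → B (spiro, Diels–Alder) → bicyclo[2.2.1] ring and cyclopropane together (cascade).

Locants: C1–C15 are those of the target skeleton in all compounds (ring A = C1(bearing C12)–C2–C3–C4–C5(gem-dimethyl)–C6; ring B = C6–C7–C8–C9–C10(methyl C15)–C11). Configurations are given in the SMILES and described in words in the names.

Assumption: the (S)-oxazaborolidinium catalyst is taken to give the C6 configuration drawn for 8; if the facial sense is the opposite, the (R)-catalyst is used.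

**Step 1**
Reactants: 1 tiglic aldehyde
Product: 2 (1E)-2-methylbuta-1,3-dien-1-yl pivalate
Conditions: KOt-Bu, THF, −78 °C; then PivCl, −78 → 0 °C
Reagents that add atoms: pivaloyl chloride (CC(C)(C)C(Cl)=O)
Why: γ-deprotonation of the enal gives the potassium dienolate, which is O-acylated (dienol ester formation); the (1E)-ester is expected to predominate and is the only isomer that can reach the s-cis conformation needed in step 4.

**Step 2**
Reactants: 3 dimedone
Product: 4 3-isobutoxy-5,5-dimethylcyclohex-2-en-1-one
Conditions: i-BuOH, p-TsOH (cat.), toluene, reflux, Dean–Stark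
Reagents that add atoms: 2-methylpropan-1-ol (CC(C)CO)
Why: acid-catalysed enol etherification of the symmetrical 1,3-dione with azeotropic removal of water gives the vinylogous ester.

**Step 3**
Reactants: 4 3-isobutoxy-5,5-dimethylcyclohex-2-en-1-one
Product: 7 3-isobutoxy-5,5-dimethyl-6-methylidenecyclohex-2-en-1-one, via Mannich base 5 (not isolated), via methiodide 6 (not isolated)
Conditions: LDA, THF, −78 °C; CH2=NMe2+ I−, −78 → 0 °C; MeI, Et2O, rt; aq. NaHCO3, CH2Cl2, rt
Reagents that add atoms: N,N-dimethylmethyleneiminium iodide (C=[N+](C)C.[I-])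
Why: kinetic α′-lithiation of the vinylogous ester (Stork–Danheiser regiochemistry), Mannich reaction with Eschenmoser's salt, N-methylation and Hofmann-type β-elimination give the α-methylene ketone.

**Step 4**
Reactants: 7 3-isobutoxy-5,5-dimethyl-6-methylidenecyclohex-2-en-1-one; 2 (1E)-2-methylbuta-1,3-dien-1-yl pivalate
Product: 8 3-isobutoxy-5,5,10-trimethyl-1-oxospiro[5.5]undeca-2,9-dien-11-yl pivalate (C6 as in the target; pivalate cis to C1)
Conditions: (S)-o-tolyl-oxazaborolidinium triflimide (20 mol %), CH2Cl2, −40 → 0 °C
Reagents that add atoms: none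
Why: Lewis-acid-catalysed asymmetric Diels–Alder reaction in which the unhindered exocyclic CH2 bonds first, the 1-acyloxy group directs "ortho" so that C11 joins the spiro carbon, the chiral oxazaborolidinium complex of the s-cis enone shields one face and sets C6, and endo approach places the pivalate cis to C1.

**Step 5**
Reactants: 8 spiro adduct
Product: 10 1-(hydroxymethyl)-5,5,10-trimethyl-3-oxospiro[5.5]undeca-1,9-dien-11-yl pivalate, via spiro-epoxide 9 (not isolated)
Conditions: ICH2Cl, MeLi·LiBr, THF, −78 → 20 °C; then 1 M H2SO4, THF, 0 °C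
Reagents that add atoms: chloroiodomethane (ClCI); water (O)
Why: 1,2-addition of chloromethyllithium to the vinylogous-ester carbonyl and closure to the oxirane, then acid opening of the 2-alkoxyvinyl oxirane with loss of isobutanol (a Stork–Danheiser-type 1,3-carbonyl transposition) gives the 3-(hydroxymethyl)enone; the oxirane centre is destroyed again and C6 and C11 are untouched.

**Step 6**
Reactants: 10 hydroxymethyl enone
Product: 11 4-hydroxy-1-(hydroxymethyl)-5,5,10-trimethyl-3-oxospiro[5.5]undeca-1,9-dien-11-yl pivalate (4-OH trans to C11)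
Conditions: KHMDS (2.3 equiv), THF, −78 °C; 2-(phenylsulfonyl)-3-phenyloxaziridine, −78 °C; aq. NH4Cl
Reagents that add atoms: 2-(phenylsulfonyl)-3-phenyloxaziridine (O=S(=O)(c1ccccc1)N1OC1c1ccccc1)
Why: kinetic α′-enolate hydroxylation (Davis oxidation) in which the bulky pivaloyloxy-bearing C11 arm sits pseudo-axial on C6 (A1,2 strain with the C1 substituent) and shields one face of the dienolate, so oxygen enters C4 trans to C11.

**Step 7**
Reactants: 11 α′-hydroxy enone pivalate
Product: 12 4-hydroxy-1-(hydroxymethyl)-5,5,10-trimethylspiro[5.5]undeca-1,8,10-trien-3-one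
Conditions: Pd(OAc)2 (5 mol %), PPh3 (20 mol %), 1,4-dioxane, 100 °C
Reagents that add atoms: none
Why: Tsuji–Trost-type ionisation of the allylic pivalate to the π-allylpalladium complex and β-hydride elimination, for which only C8 carries β-hydrogens, gives the C8=C9–C10=C11 diene; C11 becomes trigonal and C4 and C6 are unchanged.

**Step 8**
Reactants: 12 trienone diol
Product: 14 cage ketone (3-oxo analogue of the target with acetates on C4, C11 and C12), via diacetate 13 (not isolated)
Conditions: Ac2O (2.2 equiv), BF3·OEt2 (3 equiv), AcOH/CH2Cl2 1:4, −40 °C (30 min) → 0 °C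
Reagents that add atoms: acetic anhydride (CC(=O)OC(C)=O); acetic acid (CC(=O)O)
Why: Proposed new method: after in-situ O-acetylation to 13, BF3 turns the enone into a C1-centred vinylogous oxocarbenium ion (the laboratory counterpart of the chamigrenyl cation) that only C9 of the diene can reach, so C1–C9 closure gives a norbornenyl-type cation that collapses through C8–C10 (homoallyl → cyclopropylcarbinyl) to the nortricyclyl cation, which acetic acid captures at C11 from the open C7 side while the enol tautomerises to the ketone; ring A should react in the chair that keeps the C4 acetate equatorial, which puts C11 axial, the dienolate next to the developing cation and C12 on the C7 side (this sets C1, C8, C9, C10 and C11); the closest known reactions are Lewis-acid enone–olefin cation cyclisations and the acid-catalysed addition of acetic acid to norbornadiene that gives nortricyclyl acetate.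

**Step 9**
Reactants: 14 cage ketone
Product: 15 target, CNP0111873.1
Conditions: NaBH4, CeCl3·7H2O, MeOH/CH2Cl2, −78 → −40 °C; AcOH quench
Reagents that add atoms: none
Why: borohydride reduction in which hydride enters C3 equatorially from the α face because the β axial path is blocked by the syn-axial C12H2OAc and C5 methyl, giving the axial 3-OH cis to the 4-OAc, while low temperature and the acidic quench prevent 4→3 acetyl migration.

**Compound list**
1 | tiglic aldehyde, (2E)-2-methylbut-2-enal | C/C=C(\C)C=O | starting material
2 | (1E)-2-methylbuta-1,3-dien-1-yl pivalate | CC(C)(C)C(=O)O/C=C(\C)C=C | intermediate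
3 | dimedone, 5,5-dimethylcyclohexane-1,3-dione | CC1(C)CC(=O)CC(=O)C1 | starting material
4 | 3-isobutoxy-5,5-dimethylcyclohex-2-en-1-one | CC(C)COC1=CC(=O)CC(C)(C)C1 | intermediate
5 | Mannich base, 6-[(dimethylamino)methyl]-3-isobutoxy-5,5-dimethylcyclohex-2-en-1-one (racemic) | CC(C)COC1=CC(=O)C(CN(C)C)C(C)(C)C1 | intermediate (not isolated)
6 | methiodide of 5, trimethylammonium iodide (racemic) | CC(C)COC1=CC(=O)C(C[N+](C)(C)C)C(C)(C)C1.[I-] | intermediate (not isolated)
7 | 3-isobutoxy-5,5-dimethyl-6-methylidenecyclohex-2-en-1-one | C=C1C(=O)C=C(OCC(C)C)CC1(C)C | intermediate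
8 | 3-isobutoxy-5,5,10-trimethyl-1-oxospiro[5.5]undeca-2,9-dien-11-yl pivalate; C6 as in the target, pivalate cis to C1 | CC(C)COC1=CC(=O)[C@@]2(CCC=C(C)[C@@H]2OC(=O)C(C)(C)C)C(C)(C)C1 | intermediate
9 | spiro-epoxide of 8 (oxirane C1–C12–O, enol ether retained; configuration at C1 not defined) | CC(C)COC1=CC2(CO2)[C@@]3(CCC=C(C)[C@@H]3OC(=O)C(C)(C)C)C(C)(C)C1 | intermediate (not isolated)
10 | 1-(hydroxymethyl)-5,5,10-trimethyl-3-oxospiro[5.5]undeca-1,9-dien-11-yl pivalate | O=C1C=C(CO)[C@@]2(CCC=C(C)[C@@H]2OC(=O)C(C)(C)C)C(C)(C)C1 | intermediate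
11 | 4-hydroxy-1-(hydroxymethyl)-5,5,10-trimethyl-3-oxospiro[5.5]undeca-1,9-dien-11-yl pivalate; 4-OH trans to C11 | O=C1C=C(CO)[C@@]2(CCC=C(C)[C@@H]2OC(=O)C(C)(C)C)C(C)(C)[C@H]1O | intermediate
12 | 4-hydroxy-1-(hydroxymethyl)-5,5,10-trimethylspiro[5.5]undeca-1,8,10-trien-3-one; 4-OH trans to C11 | O=C1C=C(CO)[C@@]2(CC=CC(C)=C2)C(C)(C)[C@H]1O | intermediate
13 | 4-acetoxy-1-(acetoxymethyl)-5,5,10-trimethylspiro[5.5]undeca-1,8,10-trien-3-one | O=C1C=C(COC(C)=O)[C@@]2(CC=CC(C)=C2)C(C)(C)[C@H]1OC(C)=O | intermediate (not isolated)
14 | cage ketone, 3-oxo analogue of the target: C12 acetoxymethyl on the C7 side, 4-OAc equatorial, 11-OAc pointing to C7 | CC(=O)OC[C@]12CC(=O)[C@H](OC(C)=O)C(C)(C)[C@]13C[C@@H]1[C@H]2[C@]1(C)[C@H]3OC(C)=O | intermediate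
15 | CNP0111873.1: 3-OH and 4-OAc cis on the C12 face, 11-OAc pointing to C7, C12H2OAc on the C7 side | CC(=O)OC[C@]12C[C@H](O)[C@H](OC(C)=O)C(C)(C)[C@]13C[C@@H]1[C@H]2[C@]1(C)[C@H]3OC(C)=O | target

**Totals**
Total steps: 9. Longest linear sequence: 8 steps (3 → 4 → 7 → 8 → 10 → 11 → 12 → 14 → 15).

**Steps most likely to fail**

Step 8 (cascade). The diene may be protonated by the acid before the enone reacts, or ring A may cyclise through the other chair and give the C1 diastereomer. The fallback separates the events and changes the terminating nucleophile. It sets out from 12, which is acetylated on its own (Ac2O, DMAP, pyridine) to isolated 13. Cyclisation under aprotic conditions with Me2AlCl in CH2Cl2 at −78 °C traps the nortricyclyl cation with chloride as the C11 chloride of the cage ketone F1 (either C11 epimer serves). Silver-assisted acetolysis (AgOAc, AcOH, 40 °C) re-forms the cyclopropylcarbinyl cation, which takes acetate from the C7 side, and the route is rejoined at 14.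

Step 4 (Diels–Alder). The dienophile is hindered, the 2-methyl group opposes the "ortho" preference of the acyloxy group, and the catalyst's facial control is unproven on this substrate. The fallback replaces catalyst control by a covalent auxiliary that is lost later. It sets out from 1 and 7. Tiglic aldehyde is converted (KOt-Bu, then (−)-menthyl chloroformate) into the dienyl menthyl carbonate F2. An Et2AlCl-promoted Diels–Alder reaction with 7 gives the carbonate adduct F3 as C6 diastereomers, and the one with C6 as in 8 is separated by chromatography or crystallisation. The conditions of step 5 take it through the spiro-epoxide F4 to the hydroxymethyl enone carbonate F5, and the conditions of step 6 give the 4-hydroxy carbonate F6. Pd(PPh3)4 in THF at 60 °C ionises the allylic carbonate more readily than the pivalate and rejoins the route at 12.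

Step 7 (1,4-elimination). Palladium must approach the allylic pivalate anti to the ester, on the face flanked by the C5 gem-dimethyl carbon, and may not ionise it. The fallback makes the diene without a metal by ionisation and E1 loss of a proton. It sets out from 11, which is warmed in hexafluoroisopropanol with 2,6-di-tert-butylpyridine at 50–60 °C. The 2-methylcyclohexenyl cation can lose a proton only from C8, so the route is rejoined directly at 12; the fallback makes no compound outside the list (F0).

**Further compounds**
F1 | step 8 | C11 chloride of the cage ketone (11-chloro analogue of 14) | CC(=O)OC[C@]12CC(=O)[C@H](OC(C)=O)C(C)(C)[C@]13C[C@@H]1[C@H]2[C@]1(C)[C@H]3Cl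
F2 | step 4 | (1E)-2-methylbuta-1,3-dien-1-yl (1R,2S,5R)-menthyl carbonate | CC(C)[C@@H]1CC[C@@H](C)C[C@H]1OC(=O)O/C=C(\C)C=C
F3 | step 4 | menthyl carbonate analogue of 8 | CC(C)[C@@H]1CC[C@@H](C)C[C@H]1OC(=O)O[C@H]2C(C)=CCC[C@@]23C(=O)C=C(OCC(C)C)CC3(C)C
F4 | step 4 | menthyl carbonate analogue of 9 (spiro-epoxide, not isolated) | CC(C)[C@@H]1CC[C@@H](C)C[C@H]1OC(=O)O[C@H]2C(C)=CCC[C@@]23C4(CO4)C=C(OCC(C)C)CC3(C)C
F5 | step 4 | menthyl carbonate analogue of 10 | CC(C)[C@@H]1CC[C@@H](C)C[C@H]1OC(=O)O[C@H]2C(C)=CCC[C@@]23C(CO)=CC(=O)CC3(C)C
F6 | step 4 | menthyl carbonate analogue of 11 | CC(C)[C@@H]1CC[C@@H](C)C[C@H]1OC(=O)O[C@H]2C(C)=CCC[C@@]23C(CO)=CC(=O)[C@H](O)C3(C)C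
F0 | step 7 | none | none
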